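(The readings stem from a simulated flask on assumed constants; scatter was added.)

Late in the noon run, between 4.00 h and 6.00 h, 40.0% of the fresh product, meaning what newly became target or over-reacted product, was over-reacted product. Both steps draw on the reagent in the reaction phase, so if each is first order in it, its level cancels in their ratio. The over-reacted fraction of fresh product then equals a constant times the ratio of target to starting material, both as fractions of the charge. We take starting material as what has been fed less what became product. The ratio then stood at 0.691 and 0.708 at those two readings, so the noon window gives a constant of 0.572.

| flask | starting material | reagent in the second phase | protic impurity | remark | time | volume of the second phase over the first |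
|---|---|---|---|---|---|---|
| noon | 0.10 M (fed, over 6.0 h) | 1 equiv | 2.6 mM | run made earlier; the fed solution adds 1.0 times the starting volume |  |  |
| dawn | 0.10 M (fed, over 6.0 h) | 1 equiv | 9.3 mM | run made earlier; the fed solution adds 1.0 times the starting volume |  |  |
| summer | 0.10 M (fed, over 6.0 h) | 0.90 equiv | 2 mM | run made earlier; the fed solution adds 1.0 times the starting volume |  |  |
| cedar | 0.10 M (fed, over 6.0 h) | 1.00 equiv | 2.00 mM | the fed solution adds 1.0 times the starting volume | 6.0 h | 0.50 |
| birch | 0.10 M (fed, over 6.0 h) | 0.670 equiv | 8.00 mM | the fed solution adds 1.0 times the starting volume | 6.0 h | 0.50 |
| alder | 0.40 M (fed, over 6.0 h) | 1.00 equiv | 8.00 mM | the fed solution adds 1.0 times the starting volume | 6.0 h | 0.50 |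
| oak | 0.10 M (fed, over 4.0 h) | 2.00 equiv | 2.00 mM | the fed solution adds 1.0 times the starting volume | 6.0 h | 0.50 |

| run | time / h | target / % | over-reacted product / % |
|---|---|---|---|
| noon | 0.500 | 1.0 | 0 |
| noon | 0.667 | 0 | 0.6 |
| noon | 1.00 | 3.2 | 0 |
| noon | 1.50 | 4.4 | 0.5 |
| noon | 2.50 | 12.6 | 1.7 |
| noon | 4.00 | 23.8 | 8.4 |
| noon | 6.00 | 34.9 | 15.8 |
| dawn | 0.500 | 1.0 | 0 |
| dawn | 0.667 | 1.1 | 0.5 |
| dawn | 1.00 | 1.7 | 0 |
| dawn | 1.50 | 4.8 | 1.0 |
| dawn | 2.50 | 10.4 | 1.5 |
| dawn | 4.00 | 23.4 | 6.0 |
| dawn | 6.00 | 34.1 | 14.7 |
| summer | 1.33 | 3.3 | 0.4 |
| summer | 2.50 | 11.8 | 2.4 |
| summer | 4.00 | 22.6 | 7.6 |
| summer | 5.00 | 28.0 | 10.1 |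
| summer | 6.00 | 32.8 | 13.0 |

(each reading ± 0.5 percentage points)

- amounts are per litre of the starting volume; all of the dose is in the solution fed
- in the second phase: reagent in the second phase; everything else is in the first
- charges count per volume of the first phase; a concentration in a rate is the amount of a species over the volume of its own phase; every rate counts per litre of the first phase
- the analysis behind the earlier runs scatters by 0.5 percentage points, standard deviation
- steps under discussion: reagent in the reaction phase <-> reagent in the second phase; starting material -> decomposition product; starting material + reagent in the reaction phase -> target; reagent in the reaction phase + target -> over-reacted product; reagent in the reaction phase + protic impurity -> quenched reagent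
- the earlier runs hold the two phases in the same ratio of volumes as the flask asked about
- percentages count the whole charge, also what has not yet gone in

* the flasks by share of target in all that became target or over-reacted product, highest first, at 6.0 h (cedar / birch / alder / oak)
* the same order at 80 min (cedar / birch / alder / oak)
* the share of target in all that became target or over-reacted product of the flask you put first, at 6.0 h
* the share of target in all that became target or over-reacted product of the flask you put last, at 6.0 h

A second way uses another flask and another kind of reading, the whole summer run. At its end 28.4% of the product was over-reacted and the ratio was 0.605, which gives 0.469, lower than the noon figure. This way cheats, for it lays the end ratio over the whole run, yet the ratio was 0.430 at 2.50 h. Going round once more with the ratio averaged over the product as it formed, 0.459, gives 0.619 against the noon 0.572. The dawn window gives 0.693, which shows the scatter, so we carry the mean of the noon and summer figures, 0.596, as a reading no closer than that spread. This mean is the over-reaction factor, the selectivity factor of the two steps. Target should stop growing once the ratio passes 1.68.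

For birch we go round the same way. We scale the dawn run, whose impurity is close to birch's, by the reagent charge, which gives 32.7% product and a product-to-starting-material ratio of 0.486. We take the average ratio at 0.758 of the end ratio, as in summer. Pretending the product is pure target gives a target share of 78.1%. Putting that share back gives 82.9%, and the passes close on 82.0%. The noon run, close to cedar's recipe, ended at a share of 68.8%, lower than our birch figure, so we put birch first and cedar second. Alder has 4.00 times cedar's reagent per volume, and oak has twice cedar's equivalents and an early end of feed. We put these two behind cedar and oak last, by judgement, and give neither a figure of ours. Early on, we expect the ratio to follow the reagent charge per volume, and alder has twice oak's, so alder goes last there.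

The forecast reads birch > cedar > alder > oak at the end and birch > cedar > oak > alder early, with 79% for its first flask and 43% for its last, holding that “Over-reaction is therefore governed by how much reagent meets accumulated target”; its top is lower than our 82.0%.

The flask gives birch > cedar > alder > oak at the end and birch > cedar > oak > alder early, with birch at 81.4% and oak at 45.1%.

    reagent in the reaction phase ⇌ reagent in the second phase, rate k1*([reagent in the reaction phase] - [reagent in the second phase]/K1) per volume of the first phase (partition coefficient = 0.370, kL = 0.0380 /h)
    starting material → decomposition product (k = 3.90 × 10⁻⁵ /h)
    starting material + reagent in the reaction phase → target (k = 23.0 /M/h)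
    reagent in the reaction phase + target → over-reacted product (k = 13.0 /M/h)
    reagent in the reaction phase + protic impurity → quenched reagent (k = 51.0 /M/h)

Oak's conversion at the end is 85.8%. In oak the ratio went from 1.05 at 4.00 h to 2.73 at 6.00 h, across the turning value 1.68, while its target went from 37.9% to 38.7%.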